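The numbers in the tables come from a simulation for substances that don't exist, and the scatter is random.

The vessels on this bench are stirred at constant volume. Substrate and capture agent are in from the start, and reagent goes in as 3 equal portions, the first at the start.

| flask | substrate | reagent | capture agent | remark | time |
|---|---|---|---|---|---|
| gamma | 0.21 M | 5 equiv (in portions, 3) | 0.030 M | run made earlier; portions every 2.0 min |  |
| delta | 0.41 M | 5 equiv (in portions, 3) | 0.030 M | run made earlier; portions every 2.0 min |  |
| alpha | 0.30 M | 5 equiv (in portions, 3) | 0.041 M | run made earlier; portions every 2.0 min |  |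
| grey | 0.30 M | 1.70 equiv (in portions, 3) | 0.0300 M | the portions of reagent follow each other after 2.0 min, the first at the start | 8.0 min |
| blue | 0.30 M | 5.00 equiv (in portions, 3) | 0.0300 M | the portions of reagent follow each other after 2.0 min, the first at the start | 8.0 min |
| violet | 0.30 M | 5.00 equiv (in portions, 3) | 0.0500 M | the portions of reagent follow each other after 0.50 min, the first at the start | 8.0 min |
| green | 0.60 M | 5.00 equiv (in portions, 3) | 0.0300 M | the portions of reagent follow each other after 4.0 min, the first at the start | 8.0 min |

- gamma (time / min: target / %, substrate / %): 0.500: 1.8, 95.9; 1.33: 8.1, 88.0; 2.50: 17.8, 74.8; 4.00: 33.0, 54.7; 6.00: 51.2, 29.4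
- delta (time / min: target / %, substrate / %): 0.417: 3.3, 92.9; 0.833: 8.1, 86.2; 1.50: 16.1, 75.3; 3.00: 35.9, 44.9; 6.00: 59.1, 8.9
- alpha (time / min: target / %, substrate / %): 0.417: 2.0, 95.1; 0.833: 5.8, 89.5; 1.50: 13.5, 81.2; 3.00: 29.8, 56.5; 6.00: 56.6, 17.0

(scatter of a reading: 0.3 percentage points)



- ranking by amount of target, in percent of the substrate charged, from high to low, at 8.0 min (grey / blue / violet / green)
- the amount of target, in percent of the substrate charged of the flask you put first, at 8.0 min
- the amount of target, in percent of the substrate charged of the flask you put last, at 8.0 min

Take over with one quantity in hand. Let B be the concentration of the full reagent charge, τ the interval between portions and t the time. The mean portion arrives one interval late, so from the last portion on, with reagent counted as charged, the integral of reagent concentration up to t is E = B(t − τ), which in blue is 9.00 M·min, the reagent exposure.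

Treat the substrate as pseudo-first-order, with reagent counted as charged; integrating gives the fraction left as exp(−kE). The last alpha reading gives k = 0.295 M⁻¹ min⁻¹. That k gives 8.88% for the last delta reading, which stands at 8.9%.

So expect substrate left at 8.0 min of 7.03% in blue, 3.61% in violet, 2.89% in green and 40.5% in grey.

Alpha's target per substrate used at its last reading, 0.682, is my share for the flasks at 0.30 M. The gamma and delta shares at their last readings, carried in a straight line to green's 0.60 M, give 0.576. My target is then 65.7% in violet, 63.4% in blue, 55.9% in green and 40.6% in grey.

Leave violet's interval at 0.50 min: its exposure of 11.2 M·min is larger than blue's, and with one share for both that puts violet ahead.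

The forecast, which parts from this order at the top, reads blue > violet > green > grey with 64.5% and 43%, and says “Blue and violet are nearly tied”.

The flasks give violet > blue > green > grey, with 65.6%, 63.2%, 57.5% and 39.2%.

    open intermediate ⇌ target + by-product (K = 1.00 M, k = 2.80 min⁻¹)
    substrate + reagent ⇌ open intermediate (K = 28.0 M⁻¹, k = 0.260 M⁻¹ min⁻¹)
    substrate + by-product → side product (k = 0.960 M⁻¹ min⁻¹)
    open intermediate + capture agent → trapped intermediate (k = 1.30 M⁻¹ min⁻¹)

At 8.00 min blue holds 6.98% substrate, and exp(−kE) with its exposure gives 7.03%. Now take grey's neighbour, cut to 1.00 equiv of reagent with the other charges and the time held. B(t − τ) gives 1.80 M·min, so the reckoning leaves 58.8% substrate and, at alpha's share, makes 28.1% target. At 8.00 min that neighbour holds 57.5% substrate and 27.0% target.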